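**Retrosynthetic overview**
1. The enyne is made last: the C6 allyl group is extended by cross-metathesis with crotonaldehyde and Colvin homologation.
2. Ring B (tetrahydrofuran, C6–O–C9) and the C10–Br bond form second, by transannular bromoetherification of a Δ9 α,α'-trans-oxocene carbinol.
3. The C6 carbinol comes from chelation-controlled allylation of the oxocene aldehyde; the C12–Br bond comes from Appel inversion.
4. Ring A (oxocene) forms first, by ring-closing metathesis; its C7–O–C13 ether bond and C7 come from a new catalyst-controlled carbene O–H insertion.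
5. C12 and C13 come from C2-symmetric (R,R)-diepoxybutane by two copper-catalysed Grignard openings.

Assumption: locants C1–C15 follow the linear chain (C1 = alkyne CH, C15 = ethyl CH3), so the target is 3E,6S,7S,9S,10S,12S,13R with ether bridges C6–O–C9 and C7–O–C13 (an α,α'-trans oxocane).

**Route**

Step 1
Reactants: 1 (2R,3R)-1,2:3,4-diepoxybutane
Product: 2 (1R)-1-[(2R)-oxiran-2-yl]but-3-en-1-ol
Conditions: CH2=CHMgBr (0.4 equiv, 1 in excess), CuI (5 mol %), THF, −40 °C; aq. NH4Cl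
Reagents that add atoms: vinylmagnesium bromide, C=C[Mg]Br
Why: Copper-catalysed SN2 opening of a terminal epoxide by a Grignard reagent; the C2 symmetry of 1 makes both epoxides equivalent, so mono-opening gives one epoxy alcohol and the two oxygen-bearing centres (future C12 and C13) are carried over unchanged.

Step 2
Reactants: 2 (1R)-1-[(2R)-oxiran-2-yl]but-3-en-1-ol
Product: 3 tert-butyl(dimethyl){[(1R)-1-[(2R)-oxiran-2-yl]but-3-en-1-yl]oxy}silane
Conditions: TBSCl, imidazole, DMF, 0 °C to rt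
Reagents that add atoms: tert-butyldimethylsilyl chloride, CC(C)(C)[Si](C)(C)Cl
Why: Imidazole-promoted silylation of the secondary alcohol under conditions too mild for Payne rearrangement of the epoxy alcohol.

Step 3
Reactants: 3 tert-butyl(dimethyl){[(1R)-1-[(2R)-oxiran-2-yl]but-3-en-1-yl]oxy}silane
Product: 4 (3R,4R)-4-{[tert-butyl(dimethyl)silyl]oxy}hept-6-en-3-ol
Conditions: MeMgBr, CuI (10 mol %), THF, −40 °C; aq. NH4Cl at −40 °C
Reagents that add atoms: methylmagnesium bromide, C[Mg]Br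
Why: A second copper-catalysed terminal epoxide opening completes the ethyl group and frees only the C13 hydroxyl, so the two oxygens are differentiated without a selective protection (the cold quench suppresses 1,2-silyl migration).

Step 4
Reactants: 5 ethyl 2-acetylpent-4-enoate
Product: 6 ethyl 2-diazopent-4-enoate
Conditions: 4-acetamidobenzenesulfonyl azide, DBU, MeCN, 0 °C to rt
Reagents that add atoms: 4-acetamidobenzenesulfonyl azide, CC(=O)Nc1ccc(cc1)S(=O)(=O)N=[N+]=[N-]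
Why: Regitz deacylative diazo transfer, in which the acetyl group leaves as the N-acetyl sulfonamide.

Step 5
Reactants: 4 (3R,4R)-4-{[tert-butyl(dimethyl)silyl]oxy}hept-6-en-3-ol; 6 ethyl 2-diazopent-4-enoate
Product: 7 ethyl (2S)-2-{[(3R,4R)-4-{[tert-butyl(dimethyl)silyl]oxy}hept-6-en-3-yl]oxy}pent-4-enoate
Conditions: 6 (1.8 equiv, syringe pump), Cu(MeCN)4PF6 (5 mol %), (Ra,R,R)-Ph-SpiroBOX (6 mol %; the antipode is used if the sense of induction proves opposite), NaB[3,5-(CF3)2C6H3]4 (6 mol %), 4 Å molecular sieves, CH2Cl2, 0 °C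
Reagents that add atoms: none
Why: Proposed new method: a ligand-controlled, diastereoselective carbene O–H insertion of an α-allyl α-diazo ester into a hindered, β-silyloxy secondary alcohol, forming the secondary–secondary C7–O–C13 ether and setting C7 as S in one step; the monovalent copper carbene is captured by the hydroxyl lone pair to give a copper-bound oxonium ylide (enolate), whose 1,2-proton shift inside the chiral spiro-bis(oxazoline) pocket fixes the C7 configuration, while fast O–H capture and the non-coordinating borate counter-ion outrun 1,2-hydride shift and cyclopropanation; the closest known reaction type is the copper–bis(oxazoline) enantioselective O–H insertion of α-diazo esters into simple alcohols.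

Step 6
Reactants: 7 ethyl (2S)-2-{[(3R,4R)-4-{[tert-butyl(dimethyl)silyl]oxy}hept-6-en-3-yl]oxy}pent-4-enoate
Product: 8 ethyl (2S,4Z,7R,8R)-7-{[tert-butyl(dimethyl)silyl]oxy}-8-ethyl-3,6,7,8-tetrahydro-2H-oxocine-2-carboxylate
Conditions: second-generation Grubbs catalyst RuCl2(H2IMes)(PCy3)(=CHPh) (5 mol %), CH2Cl2 (2 mM), 40 °C
Reagents that add atoms: none
Why: Ring-closing metathesis to the eight-membered ring, which can hold only the Z olefin, assisted by the gauche O–C13–C12–O unit; no stereocentre is touched.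

Step 7
Reactants: 8 ethyl (2S,4Z,7R,8R)-7-{[tert-butyl(dimethyl)silyl]oxy}-8-ethyl-3,6,7,8-tetrahydro-2H-oxocine-2-carboxylate
Product: 9 ethyl (2S,4Z,7R,8R)-8-ethyl-7-hydroxy-3,6,7,8-tetrahydro-2H-oxocine-2-carboxylate
Conditions: HF·pyridine, THF/pyridine, 0 °C to rt
Reagents that add atoms: none
Why: Fluoride desilylation under buffered acidic conditions that do not epimerise the α-alkoxy ester; the ester and the C12 hydroxyl lie on opposite ring faces, so no lactone forms.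

Step 8
Reactants: 9 ethyl (2S,4Z,7R,8R)-8-ethyl-7-hydroxy-3,6,7,8-tetrahydro-2H-oxocine-2-carboxylate
Product: 10 ethyl (2S,4Z,7S,8R)-7-bromo-8-ethyl-3,6,7,8-tetrahydro-2H-oxocine-2-carboxylate
Conditions: CBr4, P(n-C8H17)3, toluene, 70 °C
Reagents that add atoms: carbon tetrabromide, BrC(Br)(Br)Br
Why: Appel bromination, in which bromide displaces the alkoxyphosphonium by SN2 and inverts C12 (R to S), placing Br trans to the C13 ethyl group.

Step 9
Reactants: 10 ethyl (2S,4Z,7S,8R)-7-bromo-8-ethyl-3,6,7,8-tetrahydro-2H-oxocine-2-carboxylate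
Product: 11 (2S,4Z,7S,8R)-7-bromo-8-ethyl-3,6,7,8-tetrahydro-2H-oxocine-2-carbaldehyde
Conditions: i-Bu2AlH (1.1 equiv), CH2Cl2, −78 °C; aq. potassium sodium tartrate
Reagents that add atoms: none
Why: Low-temperature half-reduction of the α-alkoxy ester through the stable aluminium hemiacetal; C7 does not epimerise and the secondary bromide is inert at −78 °C.

Step 10
Reactants: 11 (2S,4Z,7S,8R)-7-bromo-8-ethyl-3,6,7,8-tetrahydro-2H-oxocine-2-carbaldehyde
Product: 12 (1S)-1-[(2S,4Z,7S,8R)-7-bromo-8-ethyl-3,6,7,8-tetrahydro-2H-oxocin-2-yl]but-3-en-1-ol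
Conditions: allylSnBu3, MgBr2·OEt2, CH2Cl2, −78 to −20 °C
Reagents that add atoms: allyltributylstannane, C=CC[Sn](CCCC)(CCCC)CCCC
Why: Keck-type chelation-controlled allylation, in which MgBr2 bridges the aldehyde oxygen and the ring ether oxygen and allyl adds to the face opposite C8 (Cram chelate), giving the 6S,7S (syn) alcohol.

Step 11
Reactants: 12 (1S)-1-[(2S,4Z,7S,8R)-7-bromo-8-ethyl-3,6,7,8-tetrahydro-2H-oxocin-2-yl]but-3-en-1-ol
Product: 13 (1S,3R,4S,6S,7S,9S)-4,6-dibromo-3-ethyl-9-(prop-2-en-1-yl)-2,8-dioxabicyclo[5.2.1]decane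
Conditions: NBS (1.05 equiv), CH2Cl2, −20 to 0 °C, dark
Reagents that add atoms: N-bromosuccinimide, O=C1CCC(=O)N1Br
Why: Biomimetic transannular 5-exo bromoetherification, in which the C6 hydroxyl can reach C9 only on the ring face carrying the C7 side chain, so the bromonium sits on the other face and anti addition sets 9S and 10S while closing ring B; the ring Z-olefin with an internal nucleophile should react faster than the terminal allyl olefin.

Step 12
Reactants: 13 (1S,3R,4S,6S,7S,9S)-4,6-dibromo-3-ethyl-9-(prop-2-en-1-yl)-2,8-dioxabicyclo[5.2.1]decane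
Product: 14 (2E)-4-[(1S,3R,4S,6S,7S,9S)-4,6-dibromo-3-ethyl-2,8-dioxabicyclo[5.2.1]decan-9-yl]but-2-enal
Conditions: (E)-crotonaldehyde (10 equiv), second-generation Hoveyda–Grubbs catalyst RuCl2(H2IMes)(=CH-C6H4-2-OiPr) (5 mol %), CH2Cl2, 40 °C
Reagents that add atoms: (E)-crotonaldehyde, C/C=C/C=O
Why: Olefin cross-metathesis of a terminal olefin with crotonaldehyde, which gives the thermodynamically favoured E-enal with loss of propene.

Step 13
Reactants: 14 (2E)-4-[(1S,3R,4S,6S,7S,9S)-4,6-dibromo-3-ethyl-2,8-dioxabicyclo[5.2.1]decan-9-yl]but-2-enal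
Product: 15 (1S,3R,4S,6S,7S,9S)-4,6-dibromo-3-ethyl-9-[(2E)-pent-2-en-4-yn-1-yl]-2,8-dioxabicyclo[5.2.1]decane
Conditions: TMSCHN2, LiN(i-Pr)2, THF, −78 to 0 °C
Reagents that add atoms: (trimethylsilyl)diazomethane, C[Si](C)(C)C=[N+]=[N-]
Why: Colvin rearrangement, in which 1,2-addition of lithiated TMS-diazomethane, Peterson-type loss of silanolate and 1,2-hydride shift of the alkylidene carbene give the terminal alkyne with the E olefin intact, at a temperature where the secondary bromides are inert.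

**Compound list**
1 | (2R,3R)-1,2:3,4-diepoxybutane | C1O[C@H]1[C@H]1CO1 | starting material
2 | (1R)-1-[(2R)-oxiran-2-yl]but-3-en-1-ol | C1O[C@H]1[C@H](O)CC=C | intermediate
3 | tert-butyl(dimethyl){[(1R)-1-[(2R)-oxiran-2-yl]but-3-en-1-yl]oxy}silane | C1O[C@H]1[C@H](O[Si](C)(C)C(C)(C)C)CC=C | intermediate
4 | (3R,4R)-4-{[tert-butyl(dimethyl)silyl]oxy}hept-6-en-3-ol | CC[C@@H](O)[C@H](O[Si](C)(C)C(C)(C)C)CC=C | intermediate
5 | ethyl 2-acetylpent-4-enoate | CCOC(=O)C(CC=C)C(C)=O | starting material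
6 | ethyl 2-diazopent-4-enoate | CCOC(=O)C(=[N+]=[N-])CC=C | intermediate
7 | ethyl (2S)-2-{[(3R,4R)-4-{[tert-butyl(dimethyl)silyl]oxy}hept-6-en-3-yl]oxy}pent-4-enoate | CCOC(=O)[C@H](CC=C)O[C@H](CC)[C@H](O[Si](C)(C)C(C)(C)C)CC=C | intermediate
8 | ethyl (2S,4Z,7R,8R)-7-{[tert-butyl(dimethyl)silyl]oxy}-8-ethyl-3,6,7,8-tetrahydro-2H-oxocine-2-carboxylate | CCOC(=O)[C@@H]1C/C=C\C[C@@H](O[Si](C)(C)C(C)(C)C)[C@@H](CC)O1 | intermediate
9 | ethyl (2S,4Z,7R,8R)-8-ethyl-7-hydroxy-3,6,7,8-tetrahydro-2H-oxocine-2-carboxylate | CCOC(=O)[C@@H]1C/C=C\C[C@@H](O)[C@@H](CC)O1 | intermediate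
10 | ethyl (2S,4Z,7S,8R)-7-bromo-8-ethyl-3,6,7,8-tetrahydro-2H-oxocine-2-carboxylate | CCOC(=O)[C@@H]1C/C=C\C[C@H](Br)[C@@H](CC)O1 | intermediate
11 | (2S,4Z,7S,8R)-7-bromo-8-ethyl-3,6,7,8-tetrahydro-2H-oxocine-2-carbaldehyde | O=C[C@@H]1C/C=C\C[C@H](Br)[C@@H](CC)O1 | intermediate
12 | (1S)-1-[(2S,4Z,7S,8R)-7-bromo-8-ethyl-3,6,7,8-tetrahydro-2H-oxocin-2-yl]but-3-en-1-ol | C=CC[C@H](O)[C@@H]1C/C=C\C[C@H](Br)[C@@H](CC)O1 | intermediate
13 | (1S,3R,4S,6S,7S,9S)-4,6-dibromo-3-ethyl-9-(prop-2-en-1-yl)-2,8-dioxabicyclo[5.2.1]decane | C=CC[C@@H]1O[C@H]2C[C@@H]1O[C@H](CC)[C@@H](Br)C[C@@H]2Br | intermediate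
14 | (2E)-4-[(1S,3R,4S,6S,7S,9S)-4,6-dibromo-3-ethyl-2,8-dioxabicyclo[5.2.1]decan-9-yl]but-2-enal | O=C/C=C/C[C@@H]1O[C@H]2C[C@@H]1O[C@H](CC)[C@@H](Br)C[C@@H]2Br | intermediate
15 | (1S,3R,4S,6S,7S,9S)-4,6-dibromo-3-ethyl-9-[(2E)-pent-2-en-4-yn-1-yl]-2,8-dioxabicyclo[5.2.1]decane | C#C/C=C/C[C@@H]1O[C@H]2C[C@@H]1O[C@H](CC)[C@@H](Br)C[C@@H]2Br | target

**Step count and risks**
Total step count: 13. Longest linear sequence: 12 (steps 1–3 and 5–13; step 4 is a one-step side branch).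

The three steps most likely to fail:

Step 5 (the proposed new O–H insertion; risks are 1,2-hydride shift of the carbene, cyclopropanation and mismatched diastereocontrol). The fallback uses known auxiliary chemistry, sets out from 4 and comes back at 7. Dirhodium tetraacetate Rh2(OAc)4-catalysed O–H insertion of ethyl diazoacetate into 4 gives ethyl 2-{[(3R,4R)-4-{[tert-butyl(dimethyl)silyl]oxy}hept-6-en-3-yl]oxy}acetate F1. Saponification with LiOH gives 2-{[(3R,4R)-4-{[tert-butyl(dimethyl)silyl]oxy}hept-6-en-3-yl]oxy}acetic acid F2. Coupling through the pivaloyl mixed anhydride with lithiated (4R)-4-benzyl-1,3-oxazolidin-2-one gives (4R)-4-benzyl-3-(2-{[(3R,4R)-4-{[tert-butyl(dimethyl)silyl]oxy}hept-6-en-3-yl]oxy}acetyl)-1,3-oxazolidin-2-one F3. Evans-type glycolate alkylation (NaN(SiMe3)2, allyl iodide, −78 to −45 °C, allyl entering anti to the benzyl group) gives (4R)-4-benzyl-3-[(2S)-2-{[(3R,4R)-4-{[tert-butyl(dimethyl)silyl]oxy}hept-6-en-3-yl]oxy}pent-4-enoyl]-1,3-oxazolidin-2-one F4. EtOMgBr in EtOH/THF at 0 °C removes the auxiliary and gives 7.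

Step 6 (ring-closing metathesis of the α,α'-trans diene ester; risk of oligomers because only one gauche O–C–C–O unit is present). The fallback changes the cyclisation substrate to a 1,2-dioxygenated diene with two such units, sets out from 7 and comes back at 8. LiBH4 reduces 7 to (2S)-2-{[(3R,4R)-4-{[tert-butyl(dimethyl)silyl]oxy}hept-6-en-3-yl]oxy}pent-4-en-1-ol F5. Ac2O/pyridine gives (2S)-2-{[(3R,4R)-4-{[tert-butyl(dimethyl)silyl]oxy}hept-6-en-3-yl]oxy}pent-4-en-1-yl acetate F6. Ring-closing metathesis with second-generation Grubbs catalyst RuCl2(H2IMes)(PCy3)(=CHPh) gives [(2S,4Z,7R,8R)-7-{[tert-butyl(dimethyl)silyl]oxy}-8-ethyl-3,6,7,8-tetrahydro-2H-oxocin-2-yl]methyl acetate F7. K2CO3/MeOH gives [(2S,4Z,7R,8R)-7-{[tert-butyl(dimethyl)silyl]oxy}-8-ethyl-3,6,7,8-tetrahydro-2H-oxocin-2-yl]methanol F8. TEMPO/PhI(OAc)2 in MeCN/H2O gives (2S,4Z,7R,8R)-7-{[tert-butyl(dimethyl)silyl]oxy}-8-ethyl-3,6,7,8-tetrahydro-2H-oxocine-2-carboxylic acid F9. EtI and K2CO3 in DMF give 8.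

Step 11 (transannular bromoetherification; risk that NBS also attacks the allyl olefin, or that 6-endo closure competes). The fallback removes the second olefin by bringing in C5–C4 as an acetal, sets out from 11 and comes back at 14. Chelation-controlled addition of (1,3-dioxolan-2-ylmethyl)magnesium bromide (MgBr2·OEt2, CH2Cl2/THF, −78 °C) to 11 gives (1S)-1-[(2S,4Z,7S,8R)-7-bromo-8-ethyl-3,6,7,8-tetrahydro-2H-oxocin-2-yl]-2-(1,3-dioxolan-2-yl)ethan-1-ol F10. NBS in CH2Cl2 gives (1S,3R,4S,6S,7S,9S)-4,6-dibromo-9-[(1,3-dioxolan-2-yl)methyl]-3-ethyl-2,8-dioxabicyclo[5.2.1]decane F11. TsOH in acetone/H2O gives 2-[(1S,3R,4S,6S,7S,9S)-4,6-dibromo-3-ethyl-2,8-dioxabicyclo[5.2.1]decan-9-yl]acetaldehyde F12. Wittig olefination with (triphenylphosphoranylidene)acetaldehyde in toluene at 80 °C gives 14.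

**Further compounds**
F1 | step 5 | ethyl 2-{[(3R,4R)-4-{[tert-butyl(dimethyl)silyl]oxy}hept-6-en-3-yl]oxy}acetate | CCOC(=O)CO[C@H](CC)[C@H](O[Si](C)(C)C(C)(C)C)CC=C
F2 | step 5 | 2-{[(3R,4R)-4-{[tert-butyl(dimethyl)silyl]oxy}hept-6-en-3-yl]oxy}acetic acid | OC(=O)CO[C@H](CC)[C@H](O[Si](C)(C)C(C)(C)C)CC=C
F3 | step 5 | (4R)-4-benzyl-3-(2-{[(3R,4R)-4-{[tert-butyl(dimethyl)silyl]oxy}hept-6-en-3-yl]oxy}acetyl)-1,3-oxazolidin-2-one | O=C(CO[C@H](CC)[C@H](O[Si](C)(C)C(C)(C)C)CC=C)N1[C@H](Cc2ccccc2)COC1=O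
F4 | step 5 | (4R)-4-benzyl-3-[(2S)-2-{[(3R,4R)-4-{[tert-butyl(dimethyl)silyl]oxy}hept-6-en-3-yl]oxy}pent-4-enoyl]-1,3-oxazolidin-2-one | O=C([C@H](CC=C)O[C@H](CC)[C@H](O[Si](C)(C)C(C)(C)C)CC=C)N1[C@H](Cc2ccccc2)COC1=O
F5 | step 6 | (2S)-2-{[(3R,4R)-4-{[tert-butyl(dimethyl)silyl]oxy}hept-6-en-3-yl]oxy}pent-4-en-1-ol | OC[C@H](CC=C)O[C@H](CC)[C@H](O[Si](C)(C)C(C)(C)C)CC=C
F6 | step 6 | (2S)-2-{[(3R,4R)-4-{[tert-butyl(dimethyl)silyl]oxy}hept-6-en-3-yl]oxy}pent-4-en-1-yl acetate | CC(=O)OC[C@H](CC=C)O[C@H](CC)[C@H](O[Si](C)(C)C(C)(C)C)CC=C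
F7 | step 6 | [(2S,4Z,7R,8R)-7-{[tert-butyl(dimethyl)silyl]oxy}-8-ethyl-3,6,7,8-tetrahydro-2H-oxocin-2-yl]methyl acetate | CC(=O)OC[C@@H]1C/C=C\C[C@@H](O[Si](C)(C)C(C)(C)C)[C@@H](CC)O1
F8 | step 6 | [(2S,4Z,7R,8R)-7-{[tert-butyl(dimethyl)silyl]oxy}-8-ethyl-3,6,7,8-tetrahydro-2H-oxocin-2-yl]methanol | OC[C@@H]1C/C=C\C[C@@H](O[Si](C)(C)C(C)(C)C)[C@@H](CC)O1
F9 | step 6 | (2S,4Z,7R,8R)-7-{[tert-butyl(dimethyl)silyl]oxy}-8-ethyl-3,6,7,8-tetrahydro-2H-oxocine-2-carboxylic acid | OC(=O)[C@@H]1C/C=C\C[C@@H](O[Si](C)(C)C(C)(C)C)[C@@H](CC)O1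
F10 | step 11 | (1S)-1-[(2S,4Z,7S,8R)-7-bromo-8-ethyl-3,6,7,8-tetrahydro-2H-oxocin-2-yl]-2-(1,3-dioxolan-2-yl)ethan-1-ol | O1CCOC1C[C@H](O)[C@@H]2C/C=C\C[C@H](Br)[C@@H](CC)O2
F11 | step 11 | (1S,3R,4S,6S,7S,9S)-4,6-dibromo-9-[(1,3-dioxolan-2-yl)methyl]-3-ethyl-2,8-dioxabicyclo[5.2.1]decane | O1CCOC1C[C@@H]2O[C@H]3C[C@@H]2O[C@H](CC)[C@@H](Br)C[C@@H]3Br
F12 | step 11 | 2-[(1S,3R,4S,6S,7S,9S)-4,6-dibromo-3-ethyl-2,8-dioxabicyclo[5.2.1]decan-9-yl]acetaldehyde | O=CC[C@@H]1O[C@H]2C[C@@H]1O[C@H](CC)[C@@H](Br)C[C@@H]2Br
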